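**Plan**

Retrosynthesis: the 1,2-dioxolane is opened at C3–C4 and C5–O1 in one stroke, a polar [3+2] annulation. This is possible because ring atoms O1–O2–C3, with CH3 and CH2CO2Me on C3, are the peroxycarbenium ion of methyl acetoacetate, and C4H2–C5(CH3)(alkyl) is a 1,1-disubstituted alkene that passes through a tertiary cation at C5.
The alkene is cut at C=CH2 (Wittig), at a chain double bond (cross-metathesis) and at CH3–C(=O), back to (R)-citronellic acid: its C1 becomes ring C5, its C2 the CH2 next to the ring, its C3 the (2R)-methyl centre of the side chain.
Forward: citronellic acid → methyl ketone → cross-metathesis with 4-phenyl-1-butene → hydrogenation → methylenation; methyl 3-methylbut-3-enoate → ozonolysis in methanol → O-silylation; the two fragments are joined in the last step, which builds the only ring.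
Stereochemistry: the side-chain centre comes from the chiral pool and is never touched; C3 and C5 are both created in the annulation inside the pocket of a confined chiral counteranion.

Key step: step 7

Remark: the three starting materials are taken as articles of commerce; step 7 uses whichever hand of the catalyst proves to expose the Re face of the cationic carbon, to be settled by running both.

**Route**

Step 1
Reactants: 1 (3R)-3,7-dimethyloct-6-enoic acid [(R)-citronellic acid]
Product: 3 (4R)-4,8-dimethylnon-7-en-2-one, via dilithium gem-diolate 2 (not isolated)
Conditions: MeLi (2.2 equiv), Et2O, 0 °C to rt; inverse quench into cold 1 M HCl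
Reagents that add atoms: methyllithium, [Li]C
Why: Addition of an organolithium to a lithium carboxylate (carboxylic acid to methyl ketone) should stop at the gem-diolate 2, which releases the ketone only on hydrolysis; the stereocentre is β to the carbonyl and cannot epimerise.

Step 2
Reactants: 3 (4R)-4,8-dimethylnon-7-en-2-one; 4 but-3-en-1-ylbenzene (4-phenyl-1-butene)
Product: 5 (4R)-4-methyl-10-phenyldec-7-en-2-one (E/Z mixture)
Conditions: 4 (3 equiv), second-generation Grubbs catalyst RuCl2(=CHPh)(PCy3)(H2IMes) (3 mol %), CH2Cl2, 40 °C, argon sweep
Reagents that add atoms: none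
Why: Olefin cross-metathesis should exchange the isopropylidene end of the prenyl-type alkene for the terminal alkene partner, driven by loss of gaseous 2-methylpropene; the alkene geometry is irrelevant because the double bond is saturated in step 3.

Step 3
Reactants: 5 (4R)-4-methyl-10-phenyldec-7-en-2-one
Product: 6 (4R)-4-methyl-10-phenyldecan-2-one
Conditions: H2 (1 atm), 10% Pd/C, EtOAc, rt
Reagents that add atoms: none
Why: Heterogeneous catalytic hydrogenation should saturate the disubstituted alkene and leave the methyl ketone and the phenyl ring untouched under these mild conditions; no new stereocentre arises.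

Step 4
Reactants: 6 (4R)-4-methyl-10-phenyldecan-2-one
Product: 7 [(7R)-7,9-dimethyldec-9-en-1-yl]benzene
Conditions: Ph3PCH3Br, KOtBu, THF, 0 °C to rt
Reagents that add atoms: methyltriphenylphosphonium bromide, C[P+](c1ccccc1)(c1ccccc1)c1ccccc1.[Br-]
Why: Wittig methylenation of a methyl ketone with the non-stabilised ylide should give the 1,1-disubstituted alkene; the stereocentre is β to the carbonyl and is not endangered by enolisation.

Step 5
Reactants: 8 methyl 3-methylbut-3-enoate
Product: 11 methyl 3-hydroperoxy-3-methoxybutanoate (racemic), via primary ozonide 9 (not isolated), via carbonyl oxide 10 (not isolated)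
Conditions: O3, CH2Cl2/MeOH (4:1), −78 °C; N2 purge; concentrated cold behind a shield
Reagents that add atoms: ozone, O=[O+][O-]; methanol, CO
Why: Ozonolysis in methanol (Criegee mechanism) should fragment the primary ozonide 9 mainly to formaldehyde and the more substituted carbonyl oxide 10, which methanol traps as the α-methoxy hydroperoxide; the new centre is racemic, which is harmless because it becomes planar again in step 7.

Step 6
Reactants: 11 methyl 3-hydroperoxy-3-methoxybutanoate
Product: 12 methyl 3-methoxy-3-[(triethylsilyl)peroxy]butanoate (racemic)
Conditions: Et3SiCl, imidazole, CH2Cl2, 0 °C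
Reagents that add atoms: chlorotriethylsilane, CC[Si](Cl)(CC)CC
Why: O-Silylation of a hydroperoxide under mild base should give the silylperoxy ketal without ionising the ketal, and supplies the leaving group (OMe) and the electrofuge (Et3Si) needed in step 7.

Step 7
Reactants: 12 methyl 3-methoxy-3-[(triethylsilyl)peroxy]butanoate; 7 [(7R)-7,9-dimethyldec-9-en-1-yl]benzene
Product: 15 methyl 2-[(3R,5S)-3,5-dimethyl-5-[(2R)-2-methyl-8-phenyloctyl]-1,2-dioxolan-3-yl]acetate, via peroxycarbenium ion 13 (not isolated), via tertiary carbocation 14 (not isolated)
Conditions: 7 (1.0 equiv), 12 (1.5 equiv), imidodiphosphorimidate (IDPi) acid HN[P(=NSO2CF3)(O2C20H10Ar2)]2, Ar = 3,5-(CF3)2C6H3 (5 mol %, enantiomer giving the (3R,5S)-dioxolane), 4 Å molecular sieves, CH2Cl2, −78 °C; Et3N quench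
Reagents that add atoms: none
Why: Proposed new method: the strong chiral acid, which should rest as its Et3Si form after the first turnover, removes the methoxy group of 12 as Et3SiOMe and leaves peroxycarbenium ion 13 as a contact ion pair inside the confined anion; the CH2 terminus of alkene 7 then adds to the cationic carbon (C–C bond) to give tertiary cation 14, whose silyl-bearing distal peroxide oxygen captures the cation (O–C bond) and hands Et3Si back to the anion. The closest known reaction types are the SnCl4- or TiCl4-promoted racemic [3+2] annulation of triethylsilylperoxy ketals with alkenes and the silylium-based counteranion-directed additions of π-nucleophiles to oxocarbenium ions released from acetals by this class of acid. The 1,2-dioxolane closes as a stepwise polar [3+2] annulation whose last event is five-membered-ring capture of a trigonal carbocation by oxygen, a closure in which no π bond is broken and which therefore lies outside the exo/endo classification. C3 (R) is set by the catalyst, which must expose the Re face of 13 by telling CH3 from CH2CO2Me; C5 (S) is set in the ring closure within the same ion pair, where the ester carbonyl is expected to hold the electrophilic silicon of the closing oxygen on the face of the acetate arm, so that the branched chain on C5 turns away from silicon and C5–CH3 ends cis to CH2CO2Me. The step needs Markovnikov regiochemistry, secured by the tertiary cation that the CH2=C(CH3)R alkene gives, chemoselection for the alkene over the phenyl ring, secured by its far higher π-nucleophilicity, and catalyst control over both new centres, since the (2R)-methyl centre is insulated from both reacting carbons by a CH2 group and should exert little bias of its own.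

**Compound list**

1 | (3R)-3,7-dimethyloct-6-enoic acid [(R)-citronellic acid] | C[C@H](CCC=C(C)C)CC(=O)O | starting material
2 | dilithium (4R)-4,8-dimethylnon-7-ene-2,2-diolate | C[C@H](CCC=C(C)C)CC(C)([O-])[O-].[Li+].[Li+] | intermediate
3 | (4R)-4,8-dimethylnon-7-en-2-one | C[C@H](CCC=C(C)C)CC(C)=O | intermediate
4 | but-3-en-1-ylbenzene (4-phenyl-1-butene) | C=CCCc1ccccc1 | starting material
5 | (4R)-4-methyl-10-phenyldec-7-en-2-one (E/Z mixture) | C[C@H](CCC=CCCc1ccccc1)CC(C)=O | intermediate
6 | (4R)-4-methyl-10-phenyldecan-2-one | C[C@H](CCCCCCc1ccccc1)CC(C)=O | intermediate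
7 | [(7R)-7,9-dimethyldec-9-en-1-yl]benzene | C=C(C)C[C@H](C)CCCCCCc1ccccc1 | intermediate
8 | methyl 3-methylbut-3-enoate | COC(=O)CC(C)=C | starting material
9 | methyl 2-(4-methyl-1,2,3-trioxolan-4-yl)acetate (primary ozonide) | COC(=O)CC1(C)COOO1 | intermediate
10 | carbonyl oxide of methyl acetoacetate | COC(=O)CC(C)=[O+][O-] | intermediate
11 | methyl 3-hydroperoxy-3-methoxybutanoate (racemic) | COC(=O)CC(C)(OC)OO | intermediate
12 | methyl 3-methoxy-3-[(triethylsilyl)peroxy]butanoate (racemic) | COC(=O)CC(C)(OC)OO[Si](CC)(CC)CC | intermediate
13 | peroxycarbenium ion from 12 (counter-ion: the catalyst anion) | COC(=O)CC(C)=[O+]O[Si](CC)(CC)CC | intermediate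
14 | tertiary carbocation with the (3R) centre in place (counter-ion: the catalyst anion) | COC(=O)C[C@](C)(OO[Si](CC)(CC)CC)C[C+](C)C[C@H](C)CCCCCCc1ccccc1 | intermediate
15 | methyl 2-[(3R,5S)-3,5-dimethyl-5-[(2R)-2-methyl-8-phenyloctyl]-1,2-dioxolan-3-yl]acetate | COC(=O)C[C@@]1(C)C[C@](C)(C[C@H](C)CCCCCCc2ccccc2)OO1 | target

**Step count**

Total: 7 steps. Longest linear sequence: 5 steps (steps 1 to 4, then step 7).

**Steps most likely to fail**

Step 7 (proposed new method). Face discrimination in the ion pair may be poor at C3 or, more likely, at C5, for which no precedent exists. The peroxycarbenium ion may also lose a proton toward the ester before the alkene arrives, and the acid may shift the alkene double bond. The fallback uses known chemistry and makes the C3–CH2CO2Me bond last. From 6, addition of CH3C≡CMgBr (THF, 0 °C) would give (6R)-4,6-dimethyl-12-phenyldodec-2-yn-4-ol F1. Meyer–Schuster rearrangement (Ph3PAuNTf2 cat., toluene/MeOH) would give the enone (6R)-4,6-dimethyl-12-phenyldodec-3-en-2-one F2. Conjugate addition of H2O2 (50% aq., LiOH cat., THF/MeOH, 0 °C) and closure of the β-hydroperoxy ketone would give the cyclic peroxyhemiketal 3,5-dimethyl-5-[(2R)-2-methyl-8-phenyloctyl]-1,2-dioxolan-3-ol F3. MeOH with TsOH (cat.) would give 3-methoxy-3,5-dimethyl-5-[(2R)-2-methyl-8-phenyloctyl]-1,2-dioxolane F4. TiCl4 with 1-methoxy-1-(trimethylsilyloxy)ethene (CH2Cl2, −78 °C) would then substitute the methoxy group through the cyclic peroxycarbenium ion and return to the route at 15. This sequence does not control C5 and relies on attack anti to the larger C5 group at C3, so 15 would have to be separated from its ring stereoisomers by preparative HPLC.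

Step 5. The primary ozonide may fragment in the unwanted direction under the influence of the ester, and the hydroperoxy ketal may decompose on concentration. The fallback avoids a carbonyl oxide. From 8, ozonolysis in CH2Cl2 with Me2S work-up would give methyl acetoacetate F5 (also an article of commerce). HC(OMe)3 with TsOH (cat.) in MeOH would give methyl 3,3-dimethoxybutanoate F6. Exchange of one methoxy group for OOH with anhydrous H2O2 in Et2O (camphorsulfonic acid cat., 0 °C) would give 11, where the route is rejoined.

Step 2. Metathesis at the trisubstituted double bond may be sluggish while the terminal partner homodimerises, and the double bond may migrate. The fallback builds the chain by olefination. From 3, ozonolysis (O3, CH2Cl2, −78 °C; PPh3) would give (4R)-4-methyl-6-oxoheptanal F7. An aldehyde-selective Wittig reaction with the ylide from (3-phenylpropyl)triphenylphosphonium bromide and NaN(SiMe3)2 (THF, −78 °C) would give 5, mainly as the Z isomer, where the route is rejoined.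

**Further compounds**

F1 | step 7 | (6R)-4,6-dimethyl-12-phenyldodec-2-yn-4-ol (C4 epimers) | CC#CC(C)(O)C[C@H](C)CCCCCCc1ccccc1
F2 | step 7 | (6R)-4,6-dimethyl-12-phenyldodec-3-en-2-one (E/Z mixture) | CC(=O)C=C(C)C[C@H](C)CCCCCCc1ccccc1
F3 | step 7 | 3,5-dimethyl-5-[(2R)-2-methyl-8-phenyloctyl]-1,2-dioxolan-3-ol (ring stereoisomers) | CC1(O)CC(C)(C[C@H](C)CCCCCCc2ccccc2)OO1
F4 | step 7 | 3-methoxy-3,5-dimethyl-5-[(2R)-2-methyl-8-phenyloctyl]-1,2-dioxolane (ring stereoisomers) | COC1(C)CC(C)(C[C@H](C)CCCCCCc2ccccc2)OO1
F5 | step 5 | methyl acetoacetate | CC(=O)CC(=O)OC
F6 | step 5 | methyl 3,3-dimethoxybutanoate | COC(=O)CC(C)(OC)OC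
F7 | step 2 | (4R)-4-methyl-6-oxoheptanal | CC(=O)C[C@H](C)CCC=O
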